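## Structural features

The target 25 is a dearomatised acylphloroglucinol built from two fused six-membered rings. Ring A (C1, C2, C3, C4, C4a, C8a) is a carbocycle with an sp3 carbon C1, a ketone at C2, an enol C3=C4 carrying the C4 hydroxyl and a C4a=C8a double bond. Ring B (O1', C2', C3', C4') is a 2,3-dihydropyran-4-one fused across C4a–C8a, with O1' on C8a and the C4' carbonyl on C4a.

C1 is an all-carbon quaternary stereocentre bearing a prenyl group and a lavandulyl group, C1–CH2–CH(isopropenyl)–CH2CH=CMe2, whose methine stereocentre stands 1,3 to C1. C2' and C3' carry neighbouring cis methyl groups, and the fifth stereocentre is the benzylic carbon of the CH(Ph)CH2CO2H arm on C3, remote from all the others.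

The fragile groups are the enolised β-triketone of ring A (acidic, chelating, able to add to its own alkenes under acid), three electron-rich alkenes, the C3' hydrogen alpha to the C4' ketone (cis is the less stable arrangement), and the carboxylic acid, which lies between the oxygens on C2 and C4 and can lactonise onto either.

The real difficulty is C1: its two substituents are identical up to the second carbon, and the lavandulyl methine has no nearby functional group to direct its formation.

The key step uses the fact that in the aromatic tautomer of ring A, C1 is para to the C4 oxygen and ortho to the C2 oxygen. A phenoxide at C4 makes C1 nucleophilic, an acrylate ester on the C2 oxygen holds an electrophilic CH2 above it, and the new C–C bond closes a six-membered lactone in which C1 and the future lavandulyl carbon are 1,3 on a ring and can be related by equilibration.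

## Logic of the disconnections

25 to 24. The O–C bond of a tertiary benzylic ester is cut. The acid must be masked from step 8 onward because it would lactonise onto the C2 or C4 oxygen and would quench organometallic reagents. Nothing is gained in skeleton. The forward step must be an acidolysis mild enough for the enol and the three alkenes.

24 to 23. The C=CH2 bond of the isopropenyl group is cut back to an acetyl group. This reduces the lavandulyl group to an alpha-branched methyl ketone. The forward methylenation must be non-basic, since the centre alpha to the ketone is acyclic and epimerisable, and must tolerate the free ring A enol.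

23 to 21 (through 22). The C(=O)–CH3 bond is cut and the acyl carbon is reconnected to the C2 oxygen as a six-membered enol lactone. This turns the isolated acyclic stereocentre into a ring carbon 1,3 to C1 and masks the ring A enol. The forward step must deliver one methyl group to the lactone carbonyl and to no ring carbonyl.

21 to 19. The C1–CH2 bond is cut. Ring A becomes aromatic, C1 loses its stereocentre, and the CH2–CH(prenyl)–C(=O) unit becomes a 2-prenylacrylate on the C2 oxygen. Two stereocentres and the quaternary carbon disappear at once. The forward step must make the phenoxide react through an already substituted para carbon, on one face, at C1 and not at C3, and must let the alpha-carbon equilibrate.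

19 to 14 and 18. The ester C–O bond at the C2 oxygen is cut. This is convergent and feasible because that phenol is the only one not chelated. The forward acylation must be a mono-acylation under conditions too mild to epimerise C3'.

18 to 17 to 15 and 16. The ester is hydrolysed in the forward sense, and the allyl–vinyl C–C bond is cut to a symmetric 2-(halomethyl)acrylate and a vinyl Grignard reagent. The forward coupling must be a clean allylic substitution.

14 to 12 and 13. The ester C–O bond is cut and the acyl carbon is reconnected to the C4 oxygen as an aryl lactone. The lactone masks both the acid and the phenol that must stay out of the ring B closure, and reduces the substitution pattern to that of a coumarin. The forward opening needs a tertiary alkoxide and must not touch C3'.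

12 to 10 and 11. The benzylic C–phenyl bond is cut, restoring the coumarin C3=C4 bond. The benzylic centre is thus set late, after all Lewis-acid steps, which could racemise a benzylic carbon on a phloroglucinol ring by retro-Friedel–Crafts cleavage. The forward step must be a catalyst-controlled arylation that tolerates a ketone, a phenol and an alkene.

10 to 9. The aryl–CH2 bond of the prenyl group is cut and reconnected as a tertiary allyl ether on the neighbouring oxygen. This makes prenylation regiospecific at the only free ortho carbon. The forward step is thermal and neutral.

9 to 8. The O1'–C2' bond is cut. Both ring B stereocentres then come from one catalytic asymmetric ring closure of an ortho-hydroxyaryl enone. The forward step needs kinetic cis protonation and only one free phenol ortho to the enone, which the lactone and the ether guarantee.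

8 to 5 and 7 (7 from 6). The O–allyl bond is cut. The forward allylation must select the non-chelated hydroxyl and the branched ether.

5 to 3 and 4. The aryl–acyl bond is cut. The forward acylation must go to C8 of the coumarin.

3 to 1 and 2. The aryl–C bond and the lactone C–O bond are cut. The symmetry of 1 removes any regiochemical question.

## Other disconnections considered

Alternative 1: The cut is the C2'–C3' bond of ring B.
- Forward key step: the diazo ketone A1 (an 8-(2-diazopropanoyl)-7-ethoxy-4-phenylcoumarin with the 5-oxygen as pivalate) is decomposed by dirhodium tetrakis[N-phthaloyl-tert-leucinate], Rh2(PTTL)4 (divalent rhodium; the enantiomer that furnishes the (8R,9S) product). The carbenoid inserts into an O–CH2 hydrogen of the ethyl ether and should give the cis-dimethylchromanone A2.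
- In its favour: one catalytic step forms a C–C bond that cannot revert and sets both ring B stereocentres, and insertion next to an ether oxygen normally gives the cis isomer, which is the one needed. The same reaction type is known on simpler aryl diazo ketones.
- Against it here: A1 needs a diazo transfer onto a hindered aryl ethyl ketone. The alpha-methyl carbenoid can be lost by 1,2-hydride shift. The insertion closes a six-membered ring, slower than the usual five-membered closure, and high enantiocontrol is not assured for this class.
- Comparison: on ring B it equals the chosen route in step count (one asymmetric step). It is better in that the closure is irreversible, whereas the oxa-Michael closure of step 5 gives the cis isomer only under kinetic control. But ring B is the least demanding part of 25. A2 still contains a planar 4-phenylcoumarin, so the benzylic centre, C1 and the lavandulyl centre remain unsolved, and the later steps of the chosen plan would have to be appended. The total would be longer by the steps to A1.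

Alternative 2: The cuts are the C3–CH(Ph) bond and the O–C(=O) bond of a dihydropyranone spanning C3 and the C4 oxygen.
- Forward key step: the trione A3, whose quaternary carbon carries prenyl and (S)-lavandulyl, reacts with the ynal A4 under a chiral N-heterocyclic carbene. The carbene turns A4 into an unsaturated acyl donor, one of the two ring CH2 carbons adds to its beta-carbon and the neighbouring enol oxygen is acylated, giving the enol lactone A5 with C1 and the benzylic carbon defined.
- In its favour, and better than the chosen plan on these points: the bond-forming event (a 1,3-dicarbonyl adding to an unsaturated acyl azolium) is closer to established chemistry than the dearomatisation of step 12. Two stereocentres arise in one catalytic step. The lactone masks the acid, so no ester protecting group and no final acid treatment are needed.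
- Against it here: the configuration of C1 depends on the catalyst telling apart two CH2 groups that differ only in whether the remote quaternary carbon turns its prenyl or its lavandulyl CH2 toward them. A3 requires geminal dialkylation of a phloroglucinol with an unactivated, beta-branched chiral alkyl electrophile. The lavandulyl centre must be imported and is not created by relay. Ring B would then have to be built on a non-aromatic trione, where the alkaloid-controlled closure is untested.
- Comparison: the step count is similar or lower and the benzylic centre is handled more elegantly. But the hardest element, C1, is left to the weakest control, whereas the chosen plan ties C1 to a tether and a catalyst and derives the lavandulyl centre from it.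

Alternative 3: The cuts are the O1'–C8a bond of ring B and the C4–C4a bond of ring A, which unravel both rings to the open chain A6.
- Precursor: A6 is a quaternary carbon (the future C1) bearing prenyl, lavandulyl, a 1,3-diketone chain ending in a CH(Me)–CH(Me)–OH unit of fixed configuration, and a 2,2-dimethyl-1,3-dioxin-4-one that carries the benzylic arm as methyl ester.
- Forward key step: mild acid condenses the hydroxyl with the C8a carbonyl to close ring B. Heating then releases acetone, and the acylketene acylates C4a to close ring A and give A7, the methyl ester of 25.
- In its favour, and better than the chosen plan on these points: both closures are reliable reaction types, the regiochemistry is unambiguous, and no stereocentre is formed in the key step. The final methyl ester can be removed by base with ring A protected as its enolate.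
- Against it here: all five stereocentres, including an acyclic quaternary carbon with four different carbon chains, must be made beforehand. An alpha,alpha-dialkyl β-dicarbonyl of this kind is prone to retro-Claisen cleavage and its two acyl arms must be told apart. The β-hydroxy ketone end can epimerise or undergo retro-aldol cleavage.
- Comparison: the difficulty moves from the ring-forming step to the synthesis of A6. Mechanistically the key step is safer. In step economy it is clearly worse than the chosen route, which makes C1 and the lavandulyl centre in one operation from an aromatic compound reached in eight linear steps.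

Key step: step 12

Conventions and assumptions (chemistry only):
- Locants. Ring A of 25 is C1, C2, C3, C4, C4a, C8a and ring B is O1', C2', C3', C4'. The same ring A locants are used for the aromatic compounds 14 and 19. Compounds 3 to 12 carry ordinary coumarin locants.
- Ester choice. The acid is carried as its 2-phenylpropan-2-yl ester. A tertiary ester is needed so that neither flanking oxygen can re-close a lactone and so that Grignard reagents are tolerated. The more usual tert-butyl ester would need strong acid at the end, in the presence of an enolised triketone and three acid-sensitive alkenes, whereas the 2-phenylpropan-2-yl ester is cleaved by 1% CF3CO2H.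
- Assumption. (−)-Quinine and (S)-SEGPHOS are assumed to induce in 8 and 10 the same sense as in the closely related coumarins for which these reactions are established. Otherwise quinidine or (R)-SEGPHOS would be used.
- Structure check. The configurations written for 19 and 21 were compared centre by centre with 25 (C1 S, lactone alpha-carbon S, benzylic carbon S, C2' R, C3' S; the two prenyl groups of 21 trans on the lactone ring). They agree, and no correction is needed.

## Route

Step 1
Reactants: 1 phloroglucinol; 2 ethyl propiolate
Product: 3 5,7-dihydroxycoumarin
Conditions: ZnCl2 (1 equiv), 1,4-dioxane, 100 °C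
Reagents that add atoms: none
Why: Pechmann-type condensation: the electron-rich ring adds to the β-carbon of the propiolate and the adjacent hydroxyl lactonises with loss of ethanol; the threefold symmetry of 1 allows only one product.

Step 2
Reactants: 3 5,7-dihydroxycoumarin; 4 tigloyl chloride
Product: 5 5,7-dihydroxy-8-[(E)-2-methylbut-2-enoyl]coumarin
Conditions: AlCl3 (4 equiv), PhNO2/ClCH2CH2Cl, 0 → 40 °C; cold 1 M HCl
Reagents that add atoms: none
Why: Friedel–Crafts acylation; in 7-hydroxycoumarins C8 (ortho to the 7-hydroxyl, para to the 5-hydroxyl) is the most nucleophilic carbon, so the 8-acyl isomer should predominate and the minor 6-isomer be removed by crystallisation; a cold acidic quench keeps the ortho-hydroxy enone from closing prematurely to racemic chromanone.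

Step 3
Reactants: 6 2-methylbut-3-en-2-ol
Product: 7 tert-butyl 2-methylbut-3-en-2-yl carbonate
Conditions: n-BuLi, THF, −78 °C; then Boc2O, −78 → 20 °C
Reagents that add atoms: di-tert-butyl dicarbonate, CC(C)(C)OC(=O)OC(=O)OC(C)(C)C
Why: acylation of the lithium alkoxide by the dicarbonate (carbonate formation); prior deprotonation is needed because the tertiary alcohol is a poor nucleophile.

Step 4
Reactants: 5 5,7-dihydroxy-8-tigloylcoumarin; 7 tert-butyl 2-methylbut-3-en-2-yl carbonate
Product: 8 7-hydroxy-5-(2-methylbut-3-en-2-yloxy)-8-[(E)-2-methylbut-2-enoyl]coumarin
Conditions: Pd(PPh3)4 (5 mol%), 7 (1.1 equiv), THF, 0 °C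
Reagents that add atoms: none
Why: Tsuji–Trost O-allylation: zerovalent palladium ionises 7 to a π-(1,1-dimethylallyl) complex, carbon dioxide and tert-butoxide; the base removes the more acidic, non-chelated 5-hydroxyl proton (para to the acyl group) and the phenoxide attacks the more substituted allyl terminus under kinetic control at low temperature, while the 7-hydroxyl stays locked in its hydrogen bond to the ketone.

Step 5
Reactants: 8 7-hydroxy-5-(2-methylbut-3-en-2-yloxy)-8-tigloylcoumarin
Product: 9 (8R,9S)-cis-8,9-dimethyl-5-(2-methylbut-3-en-2-yloxy)-8,9-dihydro-2H,10H-pyrano[2,3-f]chromene-2,10-dione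
Conditions: (−)-quinine (20 mol%), chlorobenzene, 20 °C
Reagents that add atoms: none
Why: alkaloid-catalysed asymmetric intramolecular oxa-Michael addition, a reaction type established for 7-hydroxy-8-tigloylcoumarins: the quinuclidine nitrogen activates the 7-hydroxyl while the C9 hydroxyl of quinine binds the enone, so oxygen adds to one face of the β-carbon (C2' becomes R) and the enol is protonated under kinetic control (C3' becomes S, cis); the ether on the 5-oxygen ensures that no more acidic phenol captures the base.

Step 6
Reactants: 9 cis-chromanone-fused coumarin tertiary allyl ether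
Product: 10 (8R,9S)-5-hydroxy-8,9-dimethyl-6-(3-methylbut-2-enyl)-8,9-dihydro-2H,10H-pyrano[2,3-f]chromene-2,10-dione
Conditions: toluene, 120 °C, sealed tube
Reagents that add atoms: none
Why: aromatic Claisen rearrangement: the [3,3] shift carries the allyl terminus to C6, the only unsubstituted ortho carbon, which turns the tertiary ether into a normal prenyl group, and tautomerisation restores the 5-hydroxyl; neutral thermal conditions leave the cis ring B untouched.

Step 7
Reactants: 10 6-prenyl-5-hydroxy cis-chromanone-fused coumarin; 11 phenylboronic acid
Product: 12 (4S,8R,9S)-5-hydroxy-8,9-dimethyl-6-(3-methylbut-2-enyl)-4-phenyl-3,4,8,9-tetrahydro-2H,10H-pyrano[2,3-f]chromene-2,10-dione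
Conditions: Rh(acac)(C2H4)2 (5 mol%), (S)-SEGPHOS (5.5 mol%), 11 (5 equiv), 1,4-dioxane/H2O (10:1), 60 °C
Reagents that add atoms: none
Why: Hayashi–Miyaura reaction: phenyl passes from boron to monovalent rhodium and adds across the coumarin C3=C4 bond perpendicular to the ring plane, which makes the in-plane peri hydroxyl tolerable, and the oxa-π-allyl rhodium is protonated by water; the benzylic centre (coumarin C4, S) is set by the ligand, chosen by analogy with the sense known for the parent coumarin, and the base-free medium spares the lactone and C3'.

Step 8
Reactants: 12 (4S)-4-phenyl dihydrocoumarin; 13 2-phenylpropan-2-ol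
Product: 14 2-phenylpropan-2-yl (3S)-3-[(2R,3S)-5,7-dihydroxy-2,3-dimethyl-8-(3-methylbut-2-enyl)-4-oxochroman-6-yl]-3-phenylpropanoate
Conditions: 13 (4 equiv), KN(SiMe3)2 (3.5 equiv), THF, 0 °C; then 12, 0 → 20 °C; aq. NH4Cl
Reagents that add atoms: none
Why: alcoholysis (transesterification) of an aryl lactone: the tertiary alkoxide attacks the unhindered lactone carbonyl and a phenoxide leaves, which is downhill by many pKa units and so not reversed; with both phenols ionised the ring B carbonyl is a vinylogous carboxylate, so C3' is not enolised, and the tertiary ester cannot re-lactonise onto either flanking oxygen.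

Step 9
Reactants: 15 ethyl 2-(bromomethyl)acrylate; 16 2-methylprop-1-enylmagnesium bromide
Product: 17 ethyl 5-methyl-2-methylenehex-4-enoate
Conditions: CuI (10 mol%), THF, −78 → −40 °C
Reagents that add atoms: none
Why: copper-catalysed allylic substitution of a Grignard reagent on a 2-(bromomethyl)acrylate; direct and allylically transposed displacement give the same product because the allyl unit is symmetric.

Step 10
Reactants: 17 ethyl 5-methyl-2-methylenehex-4-enoate
Product: 18 5-methyl-2-methylenehex-4-enoic acid
Conditions: LiOH, THF/H2O (3:1), 20 °C; then 1 M HCl to pH 3, 0 °C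
Reagents that add atoms: lithium hydroxide, [Li+].[OH-]
Why: saponification by acyl–oxygen cleavage; the alpha-substituted acrylate resists conjugate addition of hydroxide at room temperature and the isolated alkene is inert to cold dilute acid.

Step 11
Reactants: 14 diphenol 2-phenylpropan-2-yl ester; 18 5-methyl-2-methylenehex-4-enoic acid
Product: 19 2-phenylpropan-2-yl (3S)-3-[(2R,3S)-5-hydroxy-2,3-dimethyl-8-(3-methylbut-2-enyl)-7-(5-methyl-2-methylenehex-4-enoyloxy)-4-oxochroman-6-yl]-3-phenylpropanoate
Conditions: EDC·HCl (1.2 equiv), DMAP (10 mol%), CH2Cl2, 0 °C
Reagents that add atoms: none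
Why: Steglich esterification: of the two phenols only the C2 hydroxyl (para to the ring B carbonyl, not hydrogen-bonded) reacts, the C4 hydroxyl being tied up in the chelate with the C4' carbonyl; catalytic DMAP at 0 °C keeps the medium too weakly basic to epimerise C3'.

Step 12
Reactants: 19 aryl 2-prenylacrylate (key-step precursor)
Product: 21 trans enol lactone with C1 and the lactone alpha-carbon both S, via lactone alpha-epimer 20 (not isolated)
Conditions: O-allyl-N-(9-anthracenylmethyl)cinchoninium or -cinchonidinium bromide (10 mol%, whichever pseudoenantiomer leads to the S configuration at C1), Cs2CO3 (0.5 equiv), toluene/CH2Cl2 (4:1), 4 Å molecular sieves, 0.01 M, −30 → 20 °C, held until the epimer ratio is constant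
Reagents that add atoms: none
Why: Proposed new method: Cs2CO3 removes the chelated C4 hydroxyl proton and the phenoxide enters the organic phase as a contact ion pair with the chiral ammonium; because both ortho positions of the C2 oxygen are substituted the ester plane stands perpendicular to ring A, the acrylate lies over one face with its CH2 terminus above C1, and C1, para to the phenoxide oxygen, adds to it in a vinylogous Michael reaction that forms the C1–CH2 bond, a cross-conjugated dienone and a lactone enolate, which is protonated by unreacted phenol so that substoichiometric base suffices. The six-membered lactone (C1, CH2, alpha-carbon, C=O, O, C2) closes in a 6-endo-trig mode. The closest known reaction types are the catalytic asymmetric intramolecular Michael dearomatisation of phenols and naphthols and the chiral phase-transfer alkylative dearomatisation of acylphloroglucinols; new here are the ester tether on a ring oxygen and the quaternisation of an already substituted carbon. The configuration at C1 is decided by the face on which the acrylate sits in the ion pair, hence by the catalyst, since the benzylic arm puts phenyl on one face and the ester chain on the other and gives little bias of its own. The alpha-carbon is protonated without control to give 20 and 21, and carbonate then equilibrates them through the lactone enolate toward 21, in which the alpha-prenyl group is pseudo-equatorial and trans to the pseudo-axial C1 prenyl group, whereas 20 suffers a 1,3-diaxial contact. Attack at C1 is preferred over C3 because C3 carries the branched benzylic group and would give a linearly conjugated dienone, while C1 carries only a CH2 substituent and gives a vinylogous ester; high dilution suppresses intermolecular Michael addition and acyl transfer. C3' is not endangered, because in 19 the phenoxide makes the ring B carbonyl a vinylogous carboxylate and in 21 that carbonyl is a vinylogous ester whose alpha-hydrogen is far less acidic than the anhydride-like lactone alpha-hydrogen.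

Step 13
Reactants: 21 trans enol lactone
Product: 23 methyl ketone with free ring A enol, via Weinreb amide 22 (not isolated)
Conditions: MeNH(OMe)·HCl (1.5 equiv), i-PrMgCl (3.0 equiv), THF, −20 °C; then MeMgBr (4 equiv), −20 → 0 °C; pH 4 citrate buffer
Reagents that add atoms: methylmagnesium bromide, C[Mg]Br (methyl group of 23); N,O-dimethylhydroxylamine hydrochloride, CNOC.Cl (its N(OMe)Me unit is kept only in 22)
Why: Weinreb ketone synthesis run in one pot: the enol lactone is a vinylogous anhydride and by far the most electrophilic acyl group, so the magnesium amide opens it at low temperature and releases ring A as its magnesium enolate, which shields the ring carbonyls; MeMgBr then adds once to the N-methoxy-N-methylamide, whose chelated tetrahedral intermediate survives until the mildly acidic quench, so the hindered tertiary ester is untouched and the centre alpha to the new ketone never meets base as a free ketone.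

Step 14
Reactants: 23 methyl ketone
Product: 24 2-phenylpropan-2-yl ester of 25
Conditions: Zn, CH2Br2, TiCl4, THF (reagent aged at 5 °C); then 23, CH2Cl2, 0 → 20 °C; aq. NaHCO3
Reagents that add atoms: dibromomethane, BrCBr
Why: Lombardo methylenation: the zinc–titanium methylene reagent is non-basic, so the acyclic stereocentre alpha to the methyl ketone is not epimerised; it reacts with ketones and not with esters, and the ring carbonyls are masked because the excess reagent converts the acidic enol into its metal enolate.

Step 15
Reactants: 24 2-phenylpropan-2-yl ester of 25
Product: 25 (3S)-3-[(2R,3S,8S)-5-hydroxy-2,3-dimethyl-8-(3-methylbut-2-enyl)-8-[(2S)-5-methyl-2-(prop-1-en-2-yl)hex-4-enyl]-4,7-dioxo-3,4,7,8-tetrahydro-2H-chromen-6-yl]-3-phenylpropanoic acid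
Conditions: CF3CO2H (1% v/v), i-Pr3SiH (3 equiv), CH2Cl2, 0 °C; pH 7 buffer
Reagents that add atoms: none
Why: acidolysis of a 2-phenylpropan-2-yl ester through the tertiary benzylic cation, which proceeds at an acid strength too low to protonate the trisubstituted and 1,1-disubstituted alkenes or to lactonise the acid onto the enol; the silane reduces the cation to cumene so that it cannot alkylate ring A.

## Compound list

1 | phloroglucinol (benzene-1,3,5-triol) | Oc1cc(O)cc(O)c1 | starting material
2 | ethyl propiolate | C#CC(=O)OCC | starting material
3 | 5,7-dihydroxycoumarin | O=C1C=Cc2c(O)cc(O)cc2O1 | intermediate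
4 | tigloyl chloride, (E)-2-methylbut-2-enoyl chloride | C/C=C(\C)C(=O)Cl | starting material
5 | 5,7-dihydroxy-8-[(E)-2-methylbut-2-enoyl]coumarin | C/C=C(\C)C(=O)c1c(O)cc(O)c2C=CC(=O)Oc12 | intermediate
6 | 2-methylbut-3-en-2-ol | C=CC(C)(C)O | starting material
7 | tert-butyl 2-methylbut-3-en-2-yl carbonate | C=CC(C)(C)OC(=O)OC(C)(C)C | intermediate
8 | 7-hydroxy-5-(2-methylbut-3-en-2-yloxy)-8-[(E)-2-methylbut-2-enoyl]coumarin | C/C=C(\C)C(=O)c1c(O)cc(OC(C)(C)C=C)c2C=CC(=O)Oc12 | intermediate
9 | (8R,9S)-8,9-dimethyl-5-(2-methylbut-3-en-2-yloxy)-8,9-dihydro-2H,10H-pyrano[2,3-f]chromene-2,10-dione (coumarin with the cis-dimethyl dihydropyranone fused at O7/C8) | C[C@H]1Oc2cc(OC(C)(C)C=C)c3C=CC(=O)Oc3c2C(=O)[C@H]1C | intermediate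
10 | (8R,9S)-5-hydroxy-8,9-dimethyl-6-(3-methylbut-2-enyl)-8,9-dihydro-2H,10H-pyrano[2,3-f]chromene-2,10-dione | C[C@H]1Oc2c(CC=C(C)C)c(O)c3C=CC(=O)Oc3c2C(=O)[C@H]1C | intermediate
11 | phenylboronic acid | OB(O)c1ccccc1 | starting material
12 | (4S,8R,9S)-5-hydroxy-8,9-dimethyl-6-(3-methylbut-2-enyl)-4-phenyl-3,4,8,9-tetrahydro-2H,10H-pyrano[2,3-f]chromene-2,10-dione | C[C@H]1Oc2c(CC=C(C)C)c(O)c3[C@H](c4ccccc4)CC(=O)Oc3c2C(=O)[C@H]1C | intermediate
13 | 2-phenylpropan-2-ol | CC(C)(O)c1ccccc1 | starting material
14 | 2-phenylpropan-2-yl (3S)-3-[(2R,3S)-5,7-dihydroxy-2,3-dimethyl-8-(3-methylbut-2-enyl)-4-oxochroman-6-yl]-3-phenylpropanoate | CC(C)=CCc1c(O)c([C@@H](CC(=O)OC(C)(C)c3ccccc3)c2ccccc2)c(O)c2C(=O)[C@@H](C)[C@@H](C)Oc12 | intermediate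
15 | ethyl 2-(bromomethyl)acrylate | C=C(CBr)C(=O)OCC | starting material
16 | 2-methylprop-1-enylmagnesium bromide | CC(C)=C[Mg]Br | starting material
17 | ethyl 5-methyl-2-methylenehex-4-enoate | C=C(CC=C(C)C)C(=O)OCC | intermediate
18 | 5-methyl-2-methylenehex-4-enoic acid (2-prenylacrylic acid) | C=C(CC=C(C)C)C(=O)O | intermediate
19 | 2-phenylpropan-2-yl (3S)-3-[(2R,3S)-5-hydroxy-2,3-dimethyl-8-(3-methylbut-2-enyl)-7-(5-methyl-2-methylenehex-4-enoyloxy)-4-oxochroman-6-yl]-3-phenylpropanoate (key-step precursor) | CC(C)=CCc1c(OC(=O)C(=C)CC=C(C)C)c([C@@H](CC(=O)OC(C)(C)c3ccccc3)c2ccccc2)c(O)c2C(=O)[C@@H](C)[C@@H](C)Oc12 | intermediate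
20 | lactone alpha-epimer of 21 (alpha-carbon R, the two prenyl groups cis on the lactone ring; not isolated) | CC(C)=CC[C@@]12C[C@@H](CC=C(C)C)C(=O)OC1=C([C@@H](CC(=O)OC(C)(C)c3ccccc3)c1ccccc1)C(=O)C1=C2O[C@H](C)[C@H](C)C1=O | intermediate
21 | dearomatised enol lactone (key-step product): ring A as C2=C3/C4=O/C4a=C8a dienone, C1 (S) bearing prenyl, six-membered lactone C1–CH2–CH(prenyl)–C(=O)–O–C2 with the alpha-carbon S (prenyl groups trans), C3 bearing the (S)-CH(Ph)CH2CO2CMe2Ph arm, ring B (2'R,3'S)-cis-dimethyl | CC(C)=CC[C@@]12C[C@H](CC=C(C)C)C(=O)OC1=C([C@@H](CC(=O)OC(C)(C)c3ccccc3)c1ccccc1)C(=O)C1=C2O[C@H](C)[C@H](C)C1=O | intermediate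
22 | 2-phenylpropan-2-yl (3S)-3-[(2R,3S,8S)-5-hydroxy-8-{(2S)-2-[methoxy(methyl)carbamoyl]-5-methylhex-4-enyl}-2,3-dimethyl-8-(3-methylbut-2-enyl)-4,7-dioxo-3,4,7,8-tetrahydro-2H-chromen-6-yl]-3-phenylpropanoate (Weinreb amide; not isolated) | CON(C)C(=O)[C@@H](CC=C(C)C)C[C@]1(CC=C(C)C)C(=O)C([C@@H](CC(=O)OC(C)(C)c3ccccc3)c2ccccc2)=C(O)C2=C1O[C@H](C)[C@H](C)C2=O | intermediate
23 | 2-phenylpropan-2-yl (3S)-3-[(2R,3S,8S)-8-[(2S)-2-acetyl-5-methylhex-4-enyl]-5-hydroxy-2,3-dimethyl-8-(3-methylbut-2-enyl)-4,7-dioxo-3,4,7,8-tetrahydro-2H-chromen-6-yl]-3-phenylpropanoate | CC(=O)[C@@H](CC=C(C)C)C[C@]1(CC=C(C)C)C(=O)C([C@@H](CC(=O)OC(C)(C)c3ccccc3)c2ccccc2)=C(O)C2=C1O[C@H](C)[C@H](C)C2=O | intermediate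
24 | 2-phenylpropan-2-yl ester of 25 | C=C(C)[C@@H](CC=C(C)C)C[C@]1(CC=C(C)C)C(=O)C([C@@H](CC(=O)OC(C)(C)c3ccccc3)c2ccccc2)=C(O)C2=C1O[C@H](C)[C@H](C)C2=O | intermediate
25 | (3S)-3-[(2R,3S,8S)-5-hydroxy-2,3-dimethyl-8-(3-methylbut-2-enyl)-8-[(2S)-5-methyl-2-(prop-1-en-2-yl)hex-4-enyl]-4,7-dioxo-3,4,7,8-tetrahydro-2H-chromen-6-yl]-3-phenylpropanoic acid (CNP0150579.2) | C=C(C)[C@@H](CC=C(C)C)C[C@]1(CC=C(C)C)C(=O)C([C@@H](CC(=O)O)c2ccccc2)=C(O)C2=C1O[C@H](C)[C@H](C)C2=O | target

## Step count and least certain steps

Total: 15 steps. Longest linear sequence: 12 steps (1, 2, 4, 5, 6, 7, 8, 11, 12, 13, 14, 15).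

Step 12 (key step, proposed new method). The most likely failures are reversal of the Michael addition during the base equilibration (re-aromatisation by elimination from the lactone enolate), insufficient face selection at C1, or competing acyl transfer between phenoxide and aryl ester. The fallback uses known chemistry and replaces the reversible addition by an irreversible alkylation. It sets out from 14. The non-chelated phenol is acylated (2,6-lutidine, CH2Cl2, −40 °C) with 2-(bromomethyl)acryloyl chloride F1, made from commercial 2-(bromomethyl)acrylic acid and oxalyl chloride, to give the aryl 2-(bromomethyl)acrylate F2. Under one of the same two ammonium salts (the one that gives the drawn configuration) and Cs2CO3 the phenoxide carbon C1 displaces bromide, an alkylative dearomatisation with an allylic halide of the kind known for acylphloroglucinols, and should give the alpha-methylene enol lactone F3. Conjugate addition of the cuprate from 16 and CuI with Me3SiCl (THF, −78 °C) to the exocyclic methylene supplies the missing isobutenyl carbons. Protonation and equilibration with DBU should then give 21, where the route is rejoined.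

Step 7. The most likely failure is slow insertion of the hindered, electron-rich coumarin into the rhodium–phenyl bond, so that protodeboronation of 11 wins, or insufficient face selection. The fallback gives up catalyst control. From 10, stoichiometric Ph2CuLi with Me3SiCl (THF, −78 °C) should add phenyl to give 12 together with its coumarin C4 epimer F4. Because 10 is a single enantiomer the two are diastereomers and can be separated by chromatography or crystallisation. The route is rejoined at 12.

Step 13. The most likely failure is attack of the nitrogen nucleophile at C2 or C8a (addition–elimination on the vinylogous anhydride) instead of at the lactone carbonyl, or double addition of the Grignard reagent. The fallback changes the acyl donor. From 21, Me2AlSEt (from AlMe3 and EtSH, CH2Cl2, 0 °C) should open the lactone to the S-ethyl thioester F5. Fukuyama coupling with MeZnI and PdCl2(PPh3)2 (divalent palladium precatalyst) in toluene at 20 °C then gives 23.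

Step 14. The most likely failure is loss of the titanium–zinc reagent to the acidic ring A enol, reversible hemiketal formation between the methyl ketone and the C2 enol oxygen that hides the carbonyl, or methylenation of a ring carbonyl. The fallback is a Peterson olefination. From 23, the organocerium reagent from Me3SiCH2MgCl and CeCl3 (THF, −78 °C) should add to the ketone to give the β-hydroxysilane F6 (mixture at the carbinol carbon). KH in THF at 0 °C then eliminates trimethylsilanolate to give 24.

## Further compounds

F1 | step 12 | 2-(bromomethyl)acryloyl chloride | C=C(CBr)C(=O)Cl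
F2 | step 12 | 2-phenylpropan-2-yl (3S)-3-[(2R,3S)-7-[2-(bromomethyl)acryloyloxy]-5-hydroxy-2,3-dimethyl-8-(3-methylbut-2-enyl)-4-oxochroman-6-yl]-3-phenylpropanoate | CC(C)=CCc1c(OC(=O)C(=C)CBr)c([C@@H](CC(=O)OC(C)(C)c3ccccc3)c2ccccc2)c(O)c2C(=O)[C@@H](C)[C@@H](C)Oc12
F3 | step 12 | alpha-methylene analogue of 21 (exocyclic CH2 on the lactone alpha-carbon, C1 S) | CC(C)=CC[C@@]12CC(=C)C(=O)OC1=C([C@@H](CC(=O)OC(C)(C)c3ccccc3)c1ccccc1)C(=O)C1=C2O[C@H](C)[C@H](C)C1=O
F4 | step 7 | (4R,8R,9S)-5-hydroxy-8,9-dimethyl-6-(3-methylbut-2-enyl)-4-phenyl-3,4,8,9-tetrahydro-2H,10H-pyrano[2,3-f]chromene-2,10-dione (C4 epimer of 12) | C[C@H]1Oc2c(CC=C(C)C)c(O)c3[C@@H](c4ccccc4)CC(=O)Oc3c2C(=O)[C@H]1C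
F5 | step 13 | S-ethyl thioester corresponding to 22 (C(=O)SEt in place of the N-methoxy-N-methylamide) | CCSC(=O)[C@@H](CC=C(C)C)C[C@]1(CC=C(C)C)C(=O)C([C@@H](CC(=O)OC(C)(C)c3ccccc3)c2ccccc2)=C(O)C2=C1O[C@H](C)[C@H](C)C2=O
F6 | step 14 | β-hydroxysilane from 23 (C(OH)(CH3)CH2SiMe3 in place of acetyl, carbinol configuration undefined) | C[Si](C)(C)CC(C)(O)[C@@H](CC=C(C)C)C[C@]1(CC=C(C)C)C(=O)C([C@@H](CC(=O)OC(C)(C)c3ccccc3)c2ccccc2)=C(O)C2=C1O[C@H](C)[C@H](C)C2=O
A1 | alternative 1 | 8-(2-diazopropanoyl)-7-ethoxy-2-oxo-4-phenyl-2H-chromen-5-yl pivalate | CCOc1cc(OC(=O)C(C)(C)C)c2c(c1C(=O)C(C)=[N+]=[N-])OC(=O)C=C2c1ccccc1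
A2 | alternative 1 | (8R,9S)-8,9-dimethyl-2,10-dioxo-4-phenyl-9,10-dihydro-2H,8H-pyrano[2,3-f]chromen-5-yl pivalate | C[C@H]1Oc2cc(OC(=O)C(C)(C)C)c3c(c2C(=O)[C@H]1C)OC(=O)C=C3c1ccccc1
A3 | alternative 2 | 2-[(2S)-5-methyl-2-(prop-1-en-2-yl)hex-4-enyl]-2-(3-methylbut-2-enyl)cyclohexane-1,3,5-trione | C=C(C)[C@@H](CC=C(C)C)CC1(CC=C(C)C)C(=O)CC(=O)CC1=O
A4 | alternative 2 | 3-phenylprop-2-ynal | O=CC#Cc1ccccc1
A5 | alternative 2 | enol lactone of ring A with the dihydropyranone spanning C3 and the C4 oxygen, C1 and the benzylic carbon set | C=C(C)[C@@H](CC=C(C)C)C[C@]1(CC=C(C)C)C(=O)C2=C(OC(=O)C[C@H]2c3ccccc3)C=C1O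
A6 | alternative 3 | open-chain precursor: quaternary carbon bearing prenyl, (S)-lavandulyl, the C(=O)CH2C(=O)CH(Me)CH(Me)OH chain and a 2,2-dimethyl-1,3-dioxin-4-one carrying the (S)-CH(Ph)CH2CO2Me arm | C=C(C)[C@@H](CC=C(C)C)C[C@@](CC=C(C)C)(C(=O)CC(=O)[C@@H](C)[C@@H](C)O)C1=C([C@@H](CC(=O)OC)c2ccccc2)C(=O)OC(C)(C)O1
A7 | alternative 3 | methyl ester of 25 | C=C(C)[C@@H](CC=C(C)C)C[C@]1(CC=C(C)C)C(=O)C([C@@H](CC(=O)OC)c2ccccc2)=C(O)C2=C1O[C@H](C)[C@H](C)C2=O
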